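**Retrosynthetic overview**
1. Target ⇐ fluoride/hydroxide unmasking of a bis-silyl dimethyl ester; C2=C3 ⇐ Wittig olefination of a C3 methyl ketone.
2. Oxirane (the only ring, closed late) ⇐ hydroxyl-directed peracid epoxidation of a (Z)-trisubstituted allylic alcohol; its (R)-carbinol, bought as (R)-but-3-yn-2-ol, sets C4/C5 and is then oxidised to the ketone.
3. C9–C10 ⇐ Sonogashira coupling then full hydrogenation; C5–C6 ⇐ Negishi coupling of a (Z)-iodoalkenol with the zinc reagent of methyl (R)-3-bromo-2-methylpropanoate (C7 bought).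
4. Key bond C12–C13, both stereocentres ⇐ [2,3]-Wittig rearrangement of a silylpropargyl ether of an (S,Z)-allylic alcohol from (S)-but-3-yn-2-ol (1,3-chirality transfer; the old carbinol carbon is later lost on ozonolysis).
5. Ring order: one ring only, the oxirane, formed after all C–C couplings except the C2=C3 olefination.

Assumption: (R)- and (S)-but-3-yn-2-ol and methyl (R)-3-bromo-2-methylpropanoate are bought as inexpensive single enantiomers; locants C1–C14 in the text are those of the target's tetradec-2-enedioic acid chain.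

**Step 1**
Reactants: 1 (R)-but-3-yn-2-ol
Product: 2 (R)-pent-3-yn-2-ol
Conditions: n-BuLi (2.1 equiv), THF, −78 → 0 °C; MeI, DMPU, → rt
Reagents that add atoms: iodomethane, CI
Why: The alkoxide–acetylide dianion is alkylated only at carbon (acetylide alkylation), so the bought carbinol centre is untouched.

**Step 2**
Reactants: 2 (R)-pent-3-yn-2-ol
Product: 3 (2R,3Z)-4-iodopent-3-en-2-ol
Conditions: NaAlH2(OCH2CH2OMe)2, THF, 0 °C → rt; EtOAc; I2, −78 → 0 °C
Reagents that add atoms: iodine, II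
Why: trans-Hydroalumination of the propargylic alcohol through the cyclic alkoxyalanate puts Al on the distal carbon cis to the carbinol, and iodinolysis with retention gives the Z iodoalkene.

**Step 3**
Reactants: 3 (2R,3Z)-4-iodopent-3-en-2-ol; 4 methyl (R)-3-bromo-2-methylpropanoate
Product: 6 methyl (2S,4Z,6R)-6-hydroxy-2,4-dimethylhept-4-enoate, via alkylzinc bromide 5 (not isolated)
Conditions: 4, Zn dust, I2 (cat.), DMA, 70 °C; then 3 (0.4 equiv), Pd(PPh3)2Cl2 (3 mol %), TMEDA, THF, rt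
Reagents that add atoms: none
Why: Zinc insertion then Negishi sp3–sp2 coupling proceeds with retention of the alkene geometry; the bought C7 centre is β to zinc and is not touched, and excess zinc reagent covers the free hydroxyl.

**Step 4**
Reactants: 6 methyl (2S,4Z,6R)-6-hydroxy-2,4-dimethylhept-4-enoate
Product: 7 (2S,4Z,6R)-6-hydroxy-2,4-dimethylhept-4-enal
Conditions: i-Bu2AlH (2.2 equiv), CH2Cl2, −78 °C; aq. KNaC4H4O6
Reagents that add atoms: none
Why: Half-reduction of the methyl ester stops at the tetrahedral aluminate at −78 °C (the hydroxyl is masked as its aluminium alkoxide); the crude aldehyde is used at once to avoid α-epimerisation.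

**Step 5**
Reactants: 7 (2S,4Z,6R)-6-hydroxy-2,4-dimethylhept-4-enal
Product: 8 (2R,3Z,6S,7E)-8-iodo-4,6-dimethylocta-3,7-dien-2-ol
Conditions: CrCl2, CHI3, THF, 0 °C → rt
Reagents that add atoms: iodoform, IC(I)I
Why: Takai olefination gives the (E)-iodoalkene under non-basic conditions; any Z isomer converges after the later hydrogenation.

**Step 6**
Reactants: 9 (S)-but-3-yn-2-ol
Product: 10 (4S)-pent-2-yne-1,4-diol
Conditions: n-BuLi (2.1 equiv), THF, −78 °C; (CH2O)n, → rt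
Reagents that add atoms: formaldehyde (from paraformaldehyde), C=O
Why: Acetylide addition to formaldehyde installs the future CH2OH carbon without touching the bought carbinol centre.

**Step 7**
Reactants: 10 (4S)-pent-2-yne-1,4-diol
Product: 11 (2S)-5-[(tert-butyldiphenylsilyl)oxy]pent-3-yn-2-ol
Conditions: TBDPSCl (1.0 equiv), imidazole, CH2Cl2, 0 °C
Reagents that add atoms: tert-butyl(chloro)diphenylsilane, CC(C)(C)[Si](Cl)(c1ccccc1)c1ccccc1
Why: The bulky silyl chloride silylates the primary hydroxyl selectively, and this group resists O→O migration in the next steps.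

**Step 8**
Reactants: 11 (2S)-5-[(tert-butyldiphenylsilyl)oxy]pent-3-yn-2-ol
Product: 12 (2S,3Z)-5-[(tert-butyldiphenylsilyl)oxy]pent-3-en-2-ol
Conditions: H2 (1 atm), Pd/CaCO3 poisoned with Pb(OAc)2, quinoline, EtOAc, rt
Reagents that add atoms: none
Why: syn-Semihydrogenation of the alkyne gives the Z alkene needed for the syn outcome of the rearrangement.

**Step 9**
Reactants: 12 (2S,3Z)-5-[(tert-butyldiphenylsilyl)oxy]pent-3-en-2-ol; 13 3-bromo-1-(trimethylsilyl)prop-1-yne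
Product: 14 tert-butyl(diphenyl){[(2Z,4S)-4-{[3-(trimethylsilyl)prop-2-yn-1-yl]oxy}pent-2-en-1-yl]oxy}silane
Conditions: NaH, THF/DMF, 0 °C; 13, n-Bu4NI (cat.), → rt
Reagents that add atoms: none
Why: Williamson etherification by SN2 at the propargylic bromide leaves the allylic stereocentre unchanged.

**Step 10**
Reactants: 14 tert-butyl(diphenyl){[(2Z,4S)-4-{[3-(trimethylsilyl)prop-2-yn-1-yl]oxy}pent-2-en-1-yl]oxy}silane
Product: 16 (3R,4R,5E)-3-[(tert-butyldimethylsilyl)oxy]-4-{[(tert-butyldiphenylsilyl)oxy]methyl}-1-(trimethylsilyl)hept-5-en-1-yne, via lithium alkoxide 15 (not isolated)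
Conditions: n-BuLi (1.2 equiv), THF, −78 °C; then TBSOTf, −78 → 0 °C
Reagents that add atoms: tert-butyldimethylsilyl trifluoromethanesulfonate, CC(C)(C)[Si](C)(C)OS(=O)(=O)C(F)(F)F
Why: The propargylic carbanion undergoes a suprafacial [2,3]-Wittig rearrangement through a five-membered envelope with the methyl group pseudo-equatorial (A(1,3) strain in the Z alkene), so the (S)-carbinol transfers its chirality to C13, the Z alkene with the silylalkynyl group gives the syn C12/C13 pair, and the alkoxide is trapped as its silyl ether.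

**Step 11**
Reactants: 16 (3R,4R,5E)-3-[(tert-butyldimethylsilyl)oxy]-4-{[(tert-butyldiphenylsilyl)oxy]methyl}-1-(trimethylsilyl)hept-5-en-1-yne
Product: 18 (2R,3R)-3-[(tert-butyldimethylsilyl)oxy]-2-{[(tert-butyldiphenylsilyl)oxy]methyl}-5-(trimethylsilyl)pent-4-ynoic acid, via aldehyde 17 (not isolated)
Conditions: O3, acetone/H2O (19:1), 0 °C; then NaClO2, NaH2PO4, 0 °C → rt (one pot)
Reagents that add atoms: ozone, [O-][O+]=O; water, O; sodium chlorite NaClO2, [Na+].[O-]Cl=O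
Why: Ozonolysis in wet solvent cleaves only the propenyl group (the silylalkyne is much slower) and chlorite oxidation (Pinnick type, with the peroxide formed serving as hypochlorite scavenger) gives the acid without epimerising C13.

**Step 12**
Reactants: 18 (2R,3R)-3-[(tert-butyldimethylsilyl)oxy]-2-{[(tert-butyldiphenylsilyl)oxy]methyl}-5-(trimethylsilyl)pent-4-ynoic acid
Product: 20 methyl (2R,3R)-3-[(tert-butyldimethylsilyl)oxy]-2-{[(tert-butyldiphenylsilyl)oxy]methyl}pent-4-ynoate, via silylalkyne methyl ester 19 (not isolated)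
Conditions: TMSCHN2, PhMe/MeOH, 0 °C; then K2CO3 (cat.), MeOH, rt
Reagents that add atoms: (trimethylsilyl)diazomethane, C[Si](C)(C)C=[N+]=[N-]
Why: O-Methylation by the diazoalkane is followed by methoxide-catalysed protodesilylation of the alkynylsilane, which is far faster than any enolisation of the hindered ester.

**Step 13**
Reactants: 8 (2R,3Z,6S,7E)-8-iodo-4,6-dimethylocta-3,7-dien-2-ol; 20 methyl (2R,3R)-3-[(tert-butyldimethylsilyl)oxy]-2-{[(tert-butyldiphenylsilyl)oxy]methyl}pent-4-ynoate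
Product: 21 methyl (2R,3R,6E,8S,10Z,12R)-3-[(tert-butyldimethylsilyl)oxy]-2-{[(tert-butyldiphenylsilyl)oxy]methyl}-12-hydroxy-8,10-dimethyltrideca-6,10-dien-4-ynoate
Conditions: Pd(PPh3)2Cl2 (3 mol %), CuI (5 mol %), Et3N, THF, rt
Reagents that add atoms: none
Why: Sonogashira coupling joins C9 to C10 under mild amine conditions that tolerate the free alcohol, the ester and the silyl ethers.

**Step 14**
Reactants: 21 methyl (2R,3R,6E,8S,10Z,12R)-3-[(tert-butyldimethylsilyl)oxy]-2-{[(tert-butyldiphenylsilyl)oxy]methyl}-12-hydroxy-8,10-dimethyltrideca-6,10-dien-4-ynoate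
Product: 22 methyl (2R,3R,6E,8S)-3-[(tert-butyldimethylsilyl)oxy]-2-{[(tert-butyldiphenylsilyl)oxy]methyl}-9-{(2R,3S)-3-[(1R)-1-hydroxyethyl]-2-methyloxiran-2-yl}-8-methylnon-6-en-4-ynoate
Conditions: mCPBA (1.1 equiv), CH2Cl2, 0 °C
Reagents that add atoms: 3-chloroperoxybenzoic acid, OOC(=O)c1cccc(Cl)c1
Why: In this hydroxyl-directed Prilezhaev epoxidation, A(1,3) strain holds the carbinol H in the alkene plane, so the hydrogen-bonded peracid attacks one face (threo, about 95:5 expected) and the (R)-carbinol sets C4 and C5; the electron-rich trisubstituted alkene reacts well before the enyne.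

**Step 15**
Reactants: 22 methyl (2R,3R,6E,8S)-3-[(tert-butyldimethylsilyl)oxy]-2-{[(tert-butyldiphenylsilyl)oxy]methyl}-9-{(2R,3S)-3-[(1R)-1-hydroxyethyl]-2-methyloxiran-2-yl}-8-methylnon-6-en-4-ynoate
Product: 23 methyl (2R,3S,8R)-3-[(tert-butyldimethylsilyl)oxy]-2-{[(tert-butyldiphenylsilyl)oxy]methyl}-9-{(2R,3S)-3-[(1R)-1-hydroxyethyl]-2-methyloxiran-2-yl}-8-methylnonanoate
Conditions: H2 (1 atm), Pt/C, EtOAc, rt
Reagents that add atoms: none
Why: Heterogeneous hydrogenation saturates the enyne to the C8–C11 chain; platinum limits alkene migration at allylic C7, and the trisubstituted oxirane and silyl ethers are inert.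

**Step 16**
Reactants: 23 methyl (2R,3S,8R)-3-[(tert-butyldimethylsilyl)oxy]-2-{[(tert-butyldiphenylsilyl)oxy]methyl}-9-{(2R,3S)-3-[(1R)-1-hydroxyethyl]-2-methyloxiran-2-yl}-8-methylnonanoate
Product: 24 methyl (2R,3S,8R)-9-[(2R,3R)-3-acetyl-2-methyloxiran-2-yl]-3-[(tert-butyldimethylsilyl)oxy]-2-{[(tert-butyldiphenylsilyl)oxy]methyl}-8-methylnonanoate
Conditions: Dess–Martin periodinane, CH2Cl2, 0 °C → rt
Reagents that add atoms: none
Why: Dess–Martin oxidation removes the now-spent directing carbinol as a methyl ketone; the oxirane CH cannot enolise, so C4 is safe.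

**Step 17**
Reactants: 24 methyl (2R,3S,8R)-9-[(2R,3R)-3-acetyl-2-methyloxiran-2-yl]-3-[(tert-butyldimethylsilyl)oxy]-2-{[(tert-butyldiphenylsilyl)oxy]methyl}-8-methylnonanoate
Product: 25 dimethyl (2E,4S,5R,7R,12S,13R)-12-[(tert-butyldimethylsilyl)oxy]-13-{[(tert-butyldiphenylsilyl)oxy]methyl}-4,5-epoxy-3,5,7-trimethyltetradec-2-enedioate
Conditions: Ph3P=CHCO2Me, PhMe, 90 °C
Reagents that add atoms: methyl (triphenylphosphoranylidene)acetate, COC(=O)C=P(c1ccccc1)(c1ccccc1)c1ccccc1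
Why: Wittig olefination with the stabilised, non-basic ylide is helped by the α-oxygen and places the ester trans to the larger oxiranyl group (E); the minor Z isomer is removed by chromatography.

**Step 18**
Reactants: 25 dimethyl (2E,4S,5R,7R,12S,13R)-12-[(tert-butyldimethylsilyl)oxy]-13-{[(tert-butyldiphenylsilyl)oxy]methyl}-4,5-epoxy-3,5,7-trimethyltetradec-2-enedioate
Product: 27 (2E,4S,5R,7R,12S,13R)-4,5-epoxy-12-hydroxy-13-(hydroxymethyl)-3,5,7-trimethyltetradec-2-enedioic acid (the target), via diol diester 26 (not isolated)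
Conditions: n-Bu4NF, AcOH (1:1), THF, rt; then LiOH, THF/MeOH/H2O, 0 °C → rt; aq. H3PO4 to pH 4, 0 °C
Reagents that add atoms: lithium hydroxide LiOH, [Li+].[OH-]
Why: Buffered fluoride desilylation followed by saponification of both methyl esters and cold, mild acidification keeps the acid-sensitive vinyl oxirane and leaves all five stereocentres untouched.

**Compound list**
1 | (R)-but-3-yn-2-ol | C[C@@H](O)C#C | starting material
2 | (R)-pent-3-yn-2-ol | C[C@@H](O)C#CC | intermediate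
3 | (2R,3Z)-4-iodopent-3-en-2-ol | C[C@@H](O)/C=C(\I)C | intermediate
4 | methyl (R)-3-bromo-2-methylpropanoate | BrC[C@H](C)C(=O)OC | starting material
5 | [(2R)-3-methoxy-2-methyl-3-oxopropyl]zinc bromide | Br[Zn]C[C@H](C)C(=O)OC | intermediate
6 | methyl (2S,4Z,6R)-6-hydroxy-2,4-dimethylhept-4-enoate | C[C@@H](O)/C=C(\C[C@H](C)C(=O)OC)C | intermediate
7 | (2S,4Z,6R)-6-hydroxy-2,4-dimethylhept-4-enal | C[C@@H](O)/C=C(\C[C@H](C)C=O)C | intermediate
8 | (2R,3Z,6S,7E)-8-iodo-4,6-dimethylocta-3,7-dien-2-ol | C[C@@H](O)/C=C(\C[C@H](C)/C=C/I)C | intermediate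
9 | (S)-but-3-yn-2-ol | C[C@H](O)C#C | starting material
10 | (4S)-pent-2-yne-1,4-diol | C[C@H](O)C#CCO | intermediate
11 | (2S)-5-[(tert-butyldiphenylsilyl)oxy]pent-3-yn-2-ol | C[C@H](O)C#CCO[Si](c1ccccc1)(c1ccccc1)C(C)(C)C | intermediate
12 | (2S,3Z)-5-[(tert-butyldiphenylsilyl)oxy]pent-3-en-2-ol | C[C@H](O)/C=C\CO[Si](c1ccccc1)(c1ccccc1)C(C)(C)C | intermediate
13 | 3-bromo-1-(trimethylsilyl)prop-1-yne | C[Si](C)(C)C#CCBr | starting material
14 | tert-butyl(diphenyl){[(2Z,4S)-4-{[3-(trimethylsilyl)prop-2-yn-1-yl]oxy}pent-2-en-1-yl]oxy}silane | C[C@H](OCC#C[Si](C)(C)C)/C=C\CO[Si](c1ccccc1)(c1ccccc1)C(C)(C)C | intermediate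
15 | lithium (3R,4R,5E)-4-{[(tert-butyldiphenylsilyl)oxy]methyl}-1-(trimethylsilyl)hept-5-en-1-yn-3-olate | [Li+].C[Si](C)(C)C#C[C@H]([O-])[C@@H](CO[Si](c1ccccc1)(c1ccccc1)C(C)(C)C)/C=C/C | intermediate
16 | (3R,4R,5E)-3-[(tert-butyldimethylsilyl)oxy]-4-{[(tert-butyldiphenylsilyl)oxy]methyl}-1-(trimethylsilyl)hept-5-en-1-yne | C[Si](C)(C)C#C[C@H](O[Si](C)(C)C(C)(C)C)[C@@H](CO[Si](c1ccccc1)(c1ccccc1)C(C)(C)C)/C=C/C | intermediate
17 | (2R,3R)-3-[(tert-butyldimethylsilyl)oxy]-2-{[(tert-butyldiphenylsilyl)oxy]methyl}-5-(trimethylsilyl)pent-4-ynal | C[Si](C)(C)C#C[C@H](O[Si](C)(C)C(C)(C)C)[C@@H](CO[Si](c1ccccc1)(c1ccccc1)C(C)(C)C)C=O | intermediate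
18 | (2R,3R)-3-[(tert-butyldimethylsilyl)oxy]-2-{[(tert-butyldiphenylsilyl)oxy]methyl}-5-(trimethylsilyl)pent-4-ynoic acid | C[Si](C)(C)C#C[C@H](O[Si](C)(C)C(C)(C)C)[C@@H](CO[Si](c1ccccc1)(c1ccccc1)C(C)(C)C)C(=O)O | intermediate
19 | methyl (2R,3R)-3-[(tert-butyldimethylsilyl)oxy]-2-{[(tert-butyldiphenylsilyl)oxy]methyl}-5-(trimethylsilyl)pent-4-ynoate | C[Si](C)(C)C#C[C@H](O[Si](C)(C)C(C)(C)C)[C@@H](CO[Si](c1ccccc1)(c1ccccc1)C(C)(C)C)C(=O)OC | intermediate
20 | methyl (2R,3R)-3-[(tert-butyldimethylsilyl)oxy]-2-{[(tert-butyldiphenylsilyl)oxy]methyl}pent-4-ynoate | C#C[C@H](O[Si](C)(C)C(C)(C)C)[C@@H](CO[Si](c1ccccc1)(c1ccccc1)C(C)(C)C)C(=O)OC | intermediate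
21 | methyl (2R,3R,6E,8S,10Z,12R)-3-[(tert-butyldimethylsilyl)oxy]-2-{[(tert-butyldiphenylsilyl)oxy]methyl}-12-hydroxy-8,10-dimethyltrideca-6,10-dien-4-ynoate | C[C@@H](O)/C=C(\C[C@H](C)/C=C/C#C[C@H](O[Si](C)(C)C(C)(C)C)[C@@H](CO[Si](c1ccccc1)(c1ccccc1)C(C)(C)C)C(=O)OC)C | intermediate
22 | methyl (2R,3R,6E,8S)-3-[(tert-butyldimethylsilyl)oxy]-2-{[(tert-butyldiphenylsilyl)oxy]methyl}-9-{(2R,3S)-3-[(1R)-1-hydroxyethyl]-2-methyloxiran-2-yl}-8-methylnon-6-en-4-ynoate | C[C@@H](O)[C@@H]1O[C@]1(C)C[C@H](C)/C=C/C#C[C@H](O[Si](C)(C)C(C)(C)C)[C@@H](CO[Si](c1ccccc1)(c1ccccc1)C(C)(C)C)C(=O)OC | intermediate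
23 | methyl (2R,3S,8R)-3-[(tert-butyldimethylsilyl)oxy]-2-{[(tert-butyldiphenylsilyl)oxy]methyl}-9-{(2R,3S)-3-[(1R)-1-hydroxyethyl]-2-methyloxiran-2-yl}-8-methylnonanoate | C[C@@H](O)[C@@H]1O[C@]1(C)C[C@H](C)CCCC[C@H](O[Si](C)(C)C(C)(C)C)[C@@H](CO[Si](c1ccccc1)(c1ccccc1)C(C)(C)C)C(=O)OC | intermediate
24 | methyl (2R,3S,8R)-9-[(2R,3R)-3-acetyl-2-methyloxiran-2-yl]-3-[(tert-butyldimethylsilyl)oxy]-2-{[(tert-butyldiphenylsilyl)oxy]methyl}-8-methylnonanoate | CC(=O)[C@@H]1O[C@]1(C)C[C@H](C)CCCC[C@H](O[Si](C)(C)C(C)(C)C)[C@@H](CO[Si](c1ccccc1)(c1ccccc1)C(C)(C)C)C(=O)OC | intermediate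
25 | dimethyl (2E,4S,5R,7R,12S,13R)-12-[(tert-butyldimethylsilyl)oxy]-13-{[(tert-butyldiphenylsilyl)oxy]methyl}-4,5-epoxy-3,5,7-trimethyltetradec-2-enedioate | C/C(=C\C(=O)OC)[C@@H]1O[C@]1(C)C[C@H](C)CCCC[C@H](O[Si](C)(C)C(C)(C)C)[C@@H](CO[Si](c1ccccc1)(c1ccccc1)C(C)(C)C)C(=O)OC | intermediate
26 | dimethyl (2E,4S,5R,7R,12S,13R)-4,5-epoxy-12-hydroxy-13-(hydroxymethyl)-3,5,7-trimethyltetradec-2-enedioate | C/C(=C\C(=O)OC)[C@@H]1O[C@]1(C)C[C@H](C)CCCC[C@H](O)[C@@H](CO)C(=O)OC | intermediate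
27 | (2E,4S,5R,7R,12S,13R)-4,5-epoxy-12-hydroxy-13-(hydroxymethyl)-3,5,7-trimethyltetradec-2-enedioic acid | C/C(=C\C(=O)O)[C@@H]1O[C@]1(C)C[C@H](C)CCCC[C@H](O)[C@@H](CO)C(=O)O | target

**Step count and risks**
Total step count: 18. Longest linear sequence: 13 steps (steps 6–12 from 9, then steps 13–18).

The three steps most likely to fail:

The coupling in step 3 must keep the Z geometry of a hindered iodoalkene and tolerate a free hydroxyl while using a weakly nucleophilic ester-bearing alkylzinc. The fallback sets out from 3 and 4 and comes back at 6. It replaces the preformed organozinc by a nickel-catalysed reductive cross-electrophile coupling of the two halides (NiI2 10 mol %, 4,4′-di-tert-butyl-2,2′-bipyridine, Mn powder, NaI, DMA, 40 °C), which tolerates free alcohols and makes no new compound (F0).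

The olefination in step 17 may be slow on the hindered epoxy methyl ketone and may give too much Z isomer. The fallback sets out from 24 and comes back at 25. Wittig methylenation (Ph3PCH3Br, KN(SiMe3)2, THF, −78 → 0 °C) gives the isopropenyl oxirane methyl (2R,3S,8R)-3-[(tert-butyldimethylsilyl)oxy]-2-{[(tert-butyldiphenylsilyl)oxy]methyl}-8-methyl-9-[(2R,3S)-2-methyl-3-(prop-1-en-2-yl)oxiran-2-yl]nonanoate F1. Cross-metathesis of F1 with methyl acrylate (second-generation Hoveyda–Grubbs catalyst, CH2Cl2, 40 °C) then gives the thermodynamic E enoate 25.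

The final unmasking in step 18 exposes the vinyl oxirane and the β-hydroxy ester to fluoride and hydroxide, and the hindered C14 ester may hydrolyse slowly. The fallback sets out from 25 and comes back at 27. Me3SnOH (1,2-dichloroethane, 70 °C) cleaves both methyl esters under neutral conditions to the bis-silyl diacid (2E,4S,5R,7R,12S,13R)-12-[(tert-butyldimethylsilyl)oxy]-13-{[(tert-butyldiphenylsilyl)oxy]methyl}-4,5-epoxy-3,5,7-trimethyltetradec-2-enedioic acid F2. Buffered fluoride (n-Bu4NF/AcOH, THF, rt) then removes both silyl groups from F2 to give 27.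

**Further compounds**
F0 | step 3 | none | none
F1 | step 17 | methyl (2R,3S,8R)-3-[(tert-butyldimethylsilyl)oxy]-2-{[(tert-butyldiphenylsilyl)oxy]methyl}-8-methyl-9-[(2R,3S)-2-methyl-3-(prop-1-en-2-yl)oxiran-2-yl]nonanoate | CC(=C)[C@@H]1O[C@]1(C)C[C@H](C)CCCC[C@H](O[Si](C)(C)C(C)(C)C)[C@@H](CO[Si](c1ccccc1)(c1ccccc1)C(C)(C)C)C(=O)OC
F2 | step 18 | (2E,4S,5R,7R,12S,13R)-12-[(tert-butyldimethylsilyl)oxy]-13-{[(tert-butyldiphenylsilyl)oxy]methyl}-4,5-epoxy-3,5,7-trimethyltetradec-2-enedioic acid | C/C(=C\C(=O)O)[C@@H]1O[C@]1(C)C[C@H](C)CCCC[C@H](O[Si](C)(C)C(C)(C)C)[C@@H](CO[Si](c1ccccc1)(c1ccccc1)C(C)(C)C)C(=O)O
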